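The plan rests on cutting the benzene ring at its C1–C6 and C2–C3 bonds: C1, C2 and the acyloxyethyl arm then come from a terminal alkyne, and C3–C6 with the C4 oxygen from a 2-silyloxybutadiene. The feature exploited is the sparse substitution of the aromatic ring: nothing but OH on C4 and the CH2CH2O–acyl chain on C1, para to each other. A cobalt-catalysed [4+2] cycloaddition makes both ring bonds and the carbocycle in one operation, at the 1,4-cyclohexadiene level, one dehydrogenation short of the arene. Its precursor is the but-3-ynyl ester of dotriacontanoic acid, so the C32 chain is installed before the ring exists.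

Key step: step 2

Remark: the target has no stereocentre; dotriacontanoic acid, but-3-yn-1-ol and 2-(trimethylsilyloxy)buta-1,3-diene are taken as purchased, and the moisture-sensitive cycloadduct is carried forward crude, without chromatography.

Step 1
Reactants: 1 dotriacontanoic acid; 2 but-3-yn-1-ol
Product: 3 but-3-yn-1-yl dotriacontanoate
Conditions: EDC·HCl (1.3 equiv), DMAP (0.2 equiv), 2 (1.5 equiv), CH2Cl2/THF, 40 °C
Reagents that add atoms: none
Why: Steglich esterification, in which the carbodiimide activates the acid as an O-acylisourea and DMAP relays the acyl group to the unhindered primary alcohol, while the terminal alkyne is inert and gentle warming keeps the waxy acid in solution.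

Step 2
Reactants: 3 but-3-yn-1-yl dotriacontanoate; 4 2-(trimethylsilyloxy)buta-1,3-diene
Product: 5 2-[4-(trimethylsilyloxy)cyclohexa-1,4-dien-1-yl]ethyl dotriacontanoate
Conditions: CoBr2(dppe) (10 mol%), Zn powder (20 mol%), ZnI2 (20 mol%), 4 (1.5 equiv), dry CH2Cl2, 25 °C; pentane, short plug of Et3N-deactivated silica, used crude
Reagents that add atoms: none
Why: Zn powder takes the divalent cobalt of CoBr2(dppe) down to the monovalent state while ZnI2 strips bromide, leaving a cationic dppe–cobalt centre that binds the s-cis diene 4 and the alkyne of 3 side by side; C–C coupling within this complex (oxidative cyclisation) gives an η3-allyl vinyl metallacycle at trivalent cobalt, and reductive elimination forges the second bond and releases the skipped diene 5, which is not conjugated and does not react further. The closest known reaction type is the cobalt–diphosphine catalysed neutral Diels–Alder reaction of unactivated terminal alkynes with 2-substituted butadienes, 2-silyloxybutadienes included. The single new ring, the six-membered carbocycle, is closed by an intermolecular two-bond [4+2] annulation that joins diene C1 and C4 to the two alkyne carbons. No stereocentre is created. The selectivity demanded is regiochemical: the alkyne carbon bearing the side chain has to bond to diene C1 (the CH2 of the unsubstituted vinyl end) and the alkyne CH to C4 (next to C–OSiMe3), so that the para and not the meta pattern results. This orientation is what the bisphosphine dppe delivers in combination with the 2-silyloxy substituent, an excess of diene in CH2Cl2 suppresses alkyne cyclotrimerisation, and the ester two carbons from the alkyne is a spectator.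

Step 3
Reactants: 5 2-[4-(trimethylsilyloxy)cyclohexa-1,4-dien-1-yl]ethyl dotriacontanoate
Product: 7 2-(4-hydroxyphenyl)ethyl dotriacontanoate (basalethanolide A), via aryl trimethylsilyl ether 6 (not isolated)
Conditions: DDQ (1.0 equiv), PhMe, 25 °C; filter; then 1 M aq. HCl, THF, 25 °C
Reagents that add atoms: none
Why: Oxidative aromatisation by hydride abstraction, in which DDQ removes hydride from a doubly allylic CH2 of the 1,4-cyclohexadiene and proton loss gives the aryl silyl ether, whose labile Si–O bond is then hydrolysed by dilute acid under conditions that leave the alkyl ester untouched.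

Compound list
1 | dotriacontanoic acid | CCCCCCCCCCCCCCCCCCCCCCCCCCCCCCCC(=O)O | starting material
2 | but-3-yn-1-ol | OCCC#C | starting material
3 | but-3-yn-1-yl dotriacontanoate | CCCCCCCCCCCCCCCCCCCCCCCCCCCCCCCC(=O)OCCC#C | intermediate
4 | 2-(trimethylsilyloxy)buta-1,3-diene | C=CC(=C)O[Si](C)(C)C | starting material
5 | 2-[4-(trimethylsilyloxy)cyclohexa-1,4-dien-1-yl]ethyl dotriacontanoate | CCCCCCCCCCCCCCCCCCCCCCCCCCCCCCCC(=O)OCCC1=CCC(O[Si](C)(C)C)=CC1 | intermediate
6 | 2-[4-(trimethylsilyloxy)phenyl]ethyl dotriacontanoate | CCCCCCCCCCCCCCCCCCCCCCCCCCCCCCCC(=O)OCCc1ccc(O[Si](C)(C)C)cc1 | intermediate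
7 | 2-(4-hydroxyphenyl)ethyl dotriacontanoate (basalethanolide A) | CCCCCCCCCCCCCCCCCCCCCCCCCCCCCCCC(=O)OCCc1ccc(O)cc1 | target

Total step count: 3. Longest linear sequence: 3 steps (1 to 3 to 5 to 7).

Steps most likely to fail

Step 2. The cross [4+2] may be outrun by cobalt-mediated cyclotrimerisation of the alkyne. Para control may erode with an alkyl-substituted alkyne. The silyl enol ether may hydrolyse through adventitious water and ZnI2. The waxy ester may drop out of solution. The fallback gives up the de novo ring and takes the arene from the shelf. It sets out from 1: Steglich esterification (EDC·HCl, DMAP, CH2Cl2/THF, 40 °C) with purchased 2-[4-(benzyloxy)phenyl]ethanol should give 2-[4-(benzyloxy)phenyl]ethyl dotriacontanoate F1. Hydrogenolysis of the benzyl aryl ether (H2, Pd/C, THF/EtOAc, 25 °C) leaves the homobenzylic alkyl ester intact and comes back to the route at 7.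

Step 3. The acidic hydroquinone formed from DDQ may unmask the phenol early, and the quinone may then oxidise it at the benzylic position. The enol ether may also hydrolyse before hydride abstraction, which would stall the material at the ketone level. The fallback removes the quinone oxidant and does not pass through 6. It sets out from 5: deliberate hydrolysis (1 M aq. HCl, THF, 0 °C) should give 2-(4-oxocyclohex-1-en-1-yl)ethyl dotriacontanoate F2. Aerobic palladium-catalysed dehydrogenation of the cyclohexenone to the phenol (Pd(O2CCF3)2, 2-(dimethylamino)pyridine, TsOH, O2 at 1 atm, DMSO/chlorobenzene, 80 °C) comes back to the route at 7.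

Step 1. Acylation may stay incomplete because the C32 acid dissolves poorly, and the O-acylisourea may rearrange to an unreactive N-acylurea during the slow reaction. The fallback replaces in-situ carbodiimide activation with a preformed acyl donor. It sets out from 1: oxalyl chloride with catalytic DMF in toluene at 50 °C should give dotriacontanoyl chloride F3, freed of volatiles by evaporation. Treatment with 2 and pyridine in CH2Cl2 (0 °C to 25 °C) comes back to the route at 3.

Further compounds
F1 | step 2 | 2-[4-(benzyloxy)phenyl]ethyl dotriacontanoate | CCCCCCCCCCCCCCCCCCCCCCCCCCCCCCCC(=O)OCCc1ccc(OCc2ccccc2)cc1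
F2 | step 3 | 2-(4-oxocyclohex-1-en-1-yl)ethyl dotriacontanoate | CCCCCCCCCCCCCCCCCCCCCCCCCCCCCCCC(=O)OCCC1=CCC(=O)CC1
F3 | step 1 | dotriacontanoyl chloride | CCCCCCCCCCCCCCCCCCCCCCCCCCCCCCCC(=O)Cl
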